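**Retrosynthetic overview**
1. The target is cut at the dihydropyran: a final oxa-hetero-Diels–Alder reaction joins alkylidene triketone 25 (C15) to (−)-β-pinene 12 (C10), forming the O–C(spiro) and C3′–C4′ bonds.
2. 25 comes from a Knoevenagel condensation of syncarpic acid 22 with 3-methylbutanal; 22 comes from a Dieckmann closure of diketo ester 19, assembled by two enolate acylations (methyl isobutyrate, isobutyryl chloride, acetyl chloride).
3. 12 comes from Wittig methylenation of (+)-nopinone 11; 11 comes from conjugate methyl addition to enone tosylate 9 followed by intramolecular enolate alkylation (cyclobutane closed last).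
4. 9 comes from an auxiliary-controlled Diels–Alder reaction of acrylimide 2 with siloxydiene 5, which sets the one stereocentre that dictates the pinane configuration.
5. Ring order: cyclohexene, then cyclobutane (pinane arm); triketone six-membered ring (second arm); dihydropyran last.

Assumption: the target is taken as drawn, a (1R,2R,5S)-pinane spiro-linked at C2 to a (4′R)-chromenedione. The 4′-epimer that forms beside it in the last step is removed by chromatography.

**Pinane arm**

Step 1
Reactants: 1 acryloyl chloride
Product: 2 (4S)-4-benzyl-3-(prop-2-enoyl)-1,3-oxazolidin-2-one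
Conditions: (4S)-4-benzyl-1,3-oxazolidin-2-one, n-BuLi, THF, −78 °C; then 1, −78 → 0 °C
Reagents that add atoms: (4S)-4-benzyl-1,3-oxazolidin-2-one, O=C1OC[C@H](Cc2ccccc2)N1
Why: N-acylation of the lithiated oxazolidinone by the acid chloride (imide formation); no stereocentre is formed and the auxiliary centre is untouched.

Step 2
Reactants: 3 (3E)-pent-3-en-2-one
Product: 5 tert-butyl(dimethyl)[(3E)-penta-1,3-dien-2-yloxy]silane, via lithium dienolate 4 (not isolated)
Conditions: LiN(iPr)2, THF, −78 °C; then TBSCl, HMPA, −78 °C → rt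
Reagents that add atoms: tert-butyl(chloro)dimethylsilane, CC(C)(C)[Si](C)(C)Cl
Why: kinetic deprotonation at the α′-methyl and O-silylation of the cross-conjugated enolate (silyl dienol ether formation); the E-alkene is unchanged.

Step 3
Reactants: 2 (4S)-4-benzyl-3-(prop-2-enoyl)-1,3-oxazolidin-2-one; 5 tert-butyl(dimethyl)[(3E)-penta-1,3-dien-2-yloxy]silane
Product: 6 (4S)-4-benzyl-3-[(1R,2S)-4-{[tert-butyl(dimethyl)silyl]oxy}-2-methylcyclohex-3-ene-1-carbonyl]-1,3-oxazolidin-2-one
Conditions: Et2AlCl (1.4 equiv), CH2Cl2, −78 °C; aq. NaHCO3 work-up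
Reagents that add atoms: none
Why: Evans auxiliary-controlled, Lewis-acid-promoted Diels–Alder reaction in which the diene adds to the chelated s-cis acrylimide on the face away from the benzyl group (C1 = R), the endo mode places the methyl cis to the acyl group (C2 = S), and the 2-siloxy and 4-methyl groups both direct the "para/ortho" regiochemistry.

Step 4
Reactants: 6 (the Diels–Alder imide)
Product: 7 [(1R,2R)-4-{[tert-butyl(dimethyl)silyl]oxy}-2-methylcyclohex-3-en-1-yl]methanol
Conditions: LiBH4, MeOH (1 equiv), THF, 0 °C
Reagents that add atoms: none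
Why: reductive cleavage of the exocyclic imide carbonyl to the primary alcohol with release of the auxiliary; the silyl enol ether survives hydride and both stereocentres are untouched (the C2 descriptor changes from S to R only because priorities change).

Step 5
Reactants: 7 (the primary alcohol)
Product: 8 [(1R,2R)-4-{[tert-butyl(dimethyl)silyl]oxy}-2-methylcyclohex-3-en-1-yl]methyl 4-methylbenzenesulfonate
Conditions: TsCl, Et3N, DMAP (cat.), CH2Cl2, 0 °C → rt
Reagents that add atoms: 4-methylbenzenesulfonyl chloride, Cc1ccc(cc1)S(=O)(=O)Cl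
Why: sulfonylation of the primary alcohol under basic conditions that leave the silyl enol ether intact; no stereocentre is touched.

Step 6
Reactants: 8 (the silyl enol ether tosylate)
Product: 9 [(1R)-2-methyl-4-oxocyclohex-2-en-1-yl]methyl 4-methylbenzenesulfonate
Conditions: Pd(OAc)2 (10 mol %), O2 (1 atm), DMSO, rt
Reagents that add atoms: none
Why: Saegusa–Ito oxidation, in which the divalent palladium enolate at C3 can undergo β-hydride elimination only toward C2, giving the 3-methyl enone and erasing the methyl stereocentre while C1 (R), now γ to the ketone, is kept under neutral conditions.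

Step 7
Reactants: 9 (the enone tosylate)
Product: 11 (1R,5S)-6,6-dimethylbicyclo[3.1.1]heptan-2-one ((+)-nopinone), via lithium enolate 10 (not isolated)
Conditions: Me2CuLi (1.1 equiv, from CuI and MeLi), Et2O, −78 → −20 °C; then THF, HMPA, −20 °C → rt
Reagents that add atoms: lithium dimethylcuprate, [Li+].C[Cu-]C
Why: tandem cuprate conjugate addition and intramolecular enolate C-alkylation (4-exo-tet), in which the enolate is formed regiospecifically at the carbon next to the new CMe2 group and closes onto the CH2OTs arm; C5 is the stereocentre carried from 9 and the new bridgehead C1 can only form cis across the one-carbon bridge.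

Step 8
Reactants: 11 (+)-nopinone
Product: 12 (1S,5S)-6,6-dimethyl-2-methylidenebicyclo[3.1.1]heptane ((−)-β-pinene)
Conditions: Ph3PCH3Br, KOt-Bu, THF, 0 °C → rt; then 11, rt → 50 °C
Reagents that add atoms: methyltriphenylphosphonium bromide, C[P+](c1ccccc1)(c1ccccc1)c1ccccc1.[Br-]
Why: Wittig methylenation of the ketone; the bridgehead centres cannot epimerise (the C1 descriptor changes from R to S only because priorities change).

**Triketone arm**

Step 9
Reactants: 13 methyl 2-methylpropanoate; 14 2-methylpropanoyl chloride
Product: 16 methyl 2,2,4-trimethyl-3-oxopentanoate, via lithium ester enolate 15 (not isolated)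
Conditions: LiN(iPr)2, THF, −78 °C; then cannulated into 14 (1.2 equiv), THF, −78 °C → rt
Reagents that add atoms: none
Why: crossed Claisen-type C-acylation of the ester enolate by the acid chloride; inverse addition limits proton transfer to the product and no stereocentre is formed.

Step 10
Reactants: 16 methyl 2,2,4-trimethyl-3-oxopentanoate; 17 acetyl chloride
Product: 19 methyl 2,2,4,4-tetramethyl-3,5-dioxohexanoate, via lithium ketone enolate 18 (not isolated)
Conditions: LiN(iPr)2, THF, −78 °C; then 17 (1.5 equiv), −78 → 0 °C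
Reagents that add atoms: none
Why: C-acylation of the only enolisable position (the isopropyl ketone) as its lithium enolate with an acid chloride, which favours carbon over oxygen attack; the product has no acidic hydrogen between its carbonyls, so it is not acylated further.

Step 11
Reactants: 19 methyl 2,2,4,4-tetramethyl-3,5-dioxohexanoate
Product: 22 2,2,4,4-tetramethylcyclohexane-1,3,5-trione (syncarpic acid), via lithium methyl-ketone enolate 20 (not isolated), via lithium syncarpate 21 (not isolated)
Conditions: LiN(iPr)2 (2.2 equiv), THF, −78 °C → rt; then 1 M HCl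
Reagents that add atoms: none
Why: Dieckmann-type intramolecular Claisen condensation of the methyl ketone enolate onto the ester (six-membered ring), driven by formation of the stabilised triketone enolate.

Step 12
Reactants: 22 syncarpic acid; 23 3-methylbutanal
Product: 25 2,2,4,4-tetramethyl-6-(3-methylbutylidene)cyclohexane-1,3,5-trione, via Mannich base 24 (not isolated)
Conditions: piperidine (1.1 equiv), CH2Cl2, rt; then 1 M HCl, Et2O, 0 °C
Reagents that add atoms: none
Why: Knoevenagel condensation run through the piperidine Mannich adduct, which blocks addition of a second triketone; acid then eliminates piperidine to release the alkylidene (no stereocentre, the triketone is symmetric).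

**Fragment union**

Step 13
Reactants: 25 the alkylidene triketone; 12 (−)-β-pinene
Product: 26 (1R,2R,4′R,5S)-6,6,6′,6′,8′,8′-hexamethyl-4′-(2-methylpropyl)-3′,4′-dihydrospiro[bicyclo[3.1.1]heptane-2,2′-chromene]-5′,7′(6′H,8′H)-dione (target)
Conditions: PhMe, 80 °C, sealed tube (25 in 1.3-fold excess); silica gel chromatography, then HPLC
Reagents that add atoms: none
Why: inverse-electron-demand oxa-hetero-Diels–Alder reaction in which the exocyclic CH2 of 12 bonds to the alkylidene carbon and the enone oxygen to C2 of the pinane on the face opposite the gem-dimethyl bridge (spiro centre 2R), while C4′ depends on the endo/exo orientation (bridgehead C1 under the heterodiene gives 4′R), so the 4′S epimer forms in comparable amount and is separated.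

**Compound list**
1 | acryloyl chloride | C=CC(=O)Cl | starting material
2 | (4S)-4-benzyl-3-(prop-2-enoyl)-1,3-oxazolidin-2-one | C=CC(=O)N1[C@@H](Cc2ccccc2)COC1=O | intermediate
3 | (3E)-pent-3-en-2-one | C/C=C/C(C)=O | starting material
4 | lithium (3E)-penta-1,3-dien-2-olate | [Li+].[O-]C(=C)/C=C/C | intermediate (not isolated)
5 | tert-butyl(dimethyl)[(3E)-penta-1,3-dien-2-yloxy]silane | C=C(O[Si](C)(C)C(C)(C)C)/C=C/C | intermediate
6 | (4S)-4-benzyl-3-[(1R,2S)-4-{[tert-butyl(dimethyl)silyl]oxy}-2-methylcyclohex-3-ene-1-carbonyl]-1,3-oxazolidin-2-one | O=C([C@@H]1CCC(O[Si](C)(C)C(C)(C)C)=C[C@@H]1C)N1[C@@H](Cc2ccccc2)COC1=O | intermediate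
7 | [(1R,2R)-4-{[tert-butyl(dimethyl)silyl]oxy}-2-methylcyclohex-3-en-1-yl]methanol | OC[C@@H]1CCC(O[Si](C)(C)C(C)(C)C)=C[C@@H]1C | intermediate
8 | [(1R,2R)-4-{[tert-butyl(dimethyl)silyl]oxy}-2-methylcyclohex-3-en-1-yl]methyl 4-methylbenzenesulfonate | Cc1ccc(cc1)S(=O)(=O)OC[C@@H]1CCC(O[Si](C)(C)C(C)(C)C)=C[C@@H]1C | intermediate
9 | [(1R)-2-methyl-4-oxocyclohex-2-en-1-yl]methyl 4-methylbenzenesulfonate | Cc1ccc(cc1)S(=O)(=O)OC[C@@H]1CCC(=O)C=C1C | intermediate
10 | lithium (4R)-3,3-dimethyl-4-{[(4-methylbenzenesulfonyl)oxy]methyl}cyclohex-1-en-1-olate | [Li+].[O-]C1=CC(C)(C)[C@H](COS(=O)(=O)c2ccc(C)cc2)CC1 | intermediate (not isolated)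
11 | (1R,5S)-6,6-dimethylbicyclo[3.1.1]heptan-2-one ((+)-nopinone) | CC1(C)[C@H]2CCC(=O)[C@@H]1C2 | intermediate
12 | (1S,5S)-6,6-dimethyl-2-methylidenebicyclo[3.1.1]heptane ((−)-β-pinene) | CC1(C)[C@H]2CCC(=C)[C@@H]1C2 | intermediate
13 | methyl 2-methylpropanoate | COC(=O)C(C)C | starting material
14 | 2-methylpropanoyl chloride | CC(C)C(=O)Cl | starting material
15 | lithium 1-methoxy-2-methylprop-1-en-1-olate | [Li+].[O-]C(OC)=C(C)C | intermediate (not isolated)
16 | methyl 2,2,4-trimethyl-3-oxopentanoate | COC(=O)C(C)(C)C(=O)C(C)C | intermediate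
17 | acetyl chloride | CC(=O)Cl | starting material
18 | lithium 1-methoxy-2,2,4-trimethyl-1-oxopent-3-en-3-olate | [Li+].[O-]C(=C(C)C)C(C)(C)C(=O)OC | intermediate (not isolated)
19 | methyl 2,2,4,4-tetramethyl-3,5-dioxohexanoate | COC(=O)C(C)(C)C(=O)C(C)(C)C(C)=O | intermediate
20 | lithium 6-methoxy-3,3,5,5-tetramethyl-4,6-dioxohex-1-en-2-olate | [Li+].[O-]C(=C)C(C)(C)C(=O)C(C)(C)C(=O)OC | intermediate (not isolated)
21 | lithium 4,4,6,6-tetramethyl-3,5-dioxocyclohex-1-en-1-olate (lithium syncarpate) | [Li+].[O-]C1=CC(=O)C(C)(C)C(=O)C1(C)C | intermediate (not isolated)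
22 | 2,2,4,4-tetramethylcyclohexane-1,3,5-trione (syncarpic acid) | CC1(C)C(=O)CC(=O)C(C)(C)C1=O | intermediate
23 | 3-methylbutanal | CC(C)CC=O | starting material
24 | 2,2,4,4-tetramethyl-6-[3-methyl-1-(piperidin-1-yl)butyl]cyclohexane-1,3,5-trione (racemic Mannich base) | CC(C)CC(N1CCCCC1)C1C(=O)C(C)(C)C(=O)C(C)(C)C1=O | intermediate (not isolated)
25 | 2,2,4,4-tetramethyl-6-(3-methylbutylidene)cyclohexane-1,3,5-trione | CC(C)CC=C1C(=O)C(C)(C)C(=O)C(C)(C)C1=O | intermediate
26 | (1R,2R,4′R,5S)-6,6,6′,6′,8′,8′-hexamethyl-4′-(2-methylpropyl)-3′,4′-dihydrospiro[bicyclo[3.1.1]heptane-2,2′-chromene]-5′,7′(6′H,8′H)-dione | CC(C)C[C@@H]1C[C@@]2(CC[C@H]3C[C@@H]2C3(C)C)OC2=C1C(=O)C(C)(C)C(=O)C2(C)C | target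

**Step count**
Total: 13 steps. Longest linear sequence: 8 steps (1 or 2, then 3, 4, 5, 6, 7, 8, 13). The triketone arm is 5 steps (9, 10, 11, 12, 13).

**Steps most likely to fail**

Step 7 (tandem methyl addition and cyclobutane closure). The cuprate may displace the primary tosylate, and the copper-bound enolate may be too sluggish to close a four-membered ring. The fallback sets out from 7 and comes back at 11, and never exposes a sulfonate to the cuprate. Alcohol 7 is oxidised directly under the Saegusa–Ito conditions of step 6 to (4R)-4-(hydroxymethyl)-3-methylcyclohex-2-en-1-one F2. Me2CuLi (2.5 equiv, Et2O, 0 °C) then gives (4R)-4-(hydroxymethyl)-3,3-dimethylcyclohexan-1-one F3. Tosylation (TsCl, pyridine) gives [(1R)-2,2-dimethyl-4-oxocyclohexyl]methyl 4-methylbenzenesulfonate F4. The ring is closed with NaH in refluxing DME under equilibrating conditions, where the gem-dimethyl group favours closure at the flanked α-carbon, giving 11.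

Step 3 (Diels–Alder reaction). The silyl dienol ether may be degraded by stoichiometric Et2AlCl, or react by a Mukaiyama–Michael pathway instead of cycloaddition. The fallback sets out from 5 and comes back at 7, replacing auxiliary control by catalyst control, so step 1 is no longer needed. Diene 5 and methyl acrylate are combined with a triflimide-activated B-(o-tolyl) oxazaborolidine derived from α,α-diphenylprolinol (20 mol %, CH2Cl2, −78 → −40 °C). The catalyst antipode is chosen to give methyl (1R,2S)-4-{[tert-butyl(dimethyl)silyl]oxy}-2-methylcyclohex-3-ene-1-carboxylate F1; which antipode does this must be established by correlation with 7 from step 4. LiAlH4 (Et2O, 0 °C) then reduces F1 to 7.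

Step 13 (hetero-Diels–Alder union). Isolated 25 can tautomerise to its dienol or oligomerise, β-pinene can react by an ene pathway, and the 4′-epimer is unavoidable. The fallback sets out from 22 and 23 and comes back at 26, and avoids isolating the heterodiene. Reductive alkylation of 22 with 23 (L-proline cat., Hantzsch ester, CH2Cl2, rt) gives 2,2,4,4-tetramethyl-6-(3-methylbutyl)cyclohexane-1,3,5-trione F5. F5 is then dehydrogenated with Ag2O and TEMPO in PhMe in the presence of 12, so that 25 is generated slowly at low concentration and trapped as 26. This does not change the 4′-epimer ratio, so the chromatographic separation remains.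

**Further compounds**
F1 | step 3 | methyl (1R,2S)-4-{[tert-butyl(dimethyl)silyl]oxy}-2-methylcyclohex-3-ene-1-carboxylate | COC(=O)[C@@H]1CCC(O[Si](C)(C)C(C)(C)C)=C[C@@H]1C
F2 | step 7 | (4R)-4-(hydroxymethyl)-3-methylcyclohex-2-en-1-one | O=C1C=C(C)[C@H](CO)CC1
F3 | step 7 | (4R)-4-(hydroxymethyl)-3,3-dimethylcyclohexan-1-one | O=C1CC(C)(C)[C@H](CO)CC1
F4 | step 7 | [(1R)-2,2-dimethyl-4-oxocyclohexyl]methyl 4-methylbenzenesulfonate | O=C1CC(C)(C)[C@H](COS(=O)(=O)c2ccc(C)cc2)CC1
F5 | step 13 | 2,2,4,4-tetramethyl-6-(3-methylbutyl)cyclohexane-1,3,5-trione | CC(C)CCC1C(=O)C(C)(C)C(=O)C(C)(C)C1=O
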